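## Retrosynthetic overview

1. C2–C3 is cut last: the acetic acid arm is added to a C3 peroxycarbenium ion (3-methoxy-1,2-dioxane plus a ketene bis-silyl acetal), with axial attack setting C3.
2. The only ring, the 1,2-dioxane, is closed in step 9: the O–C6 bond comes from cobalt-mediated hydroperoxysilylation of a C6 ethylidene alkene, the O–C3 bond from peroxy-acetalisation onto a C3 dimethyl acetal.
3. C4–C5 is the key bond: the dissonant 1,4-dioxygen pattern C3/C6 is traced to a γ-keto aldehyde made by oxidative enamine (SOMO, enolonium-type) coupling of butanal with the silyl enol ether of the side-chain methyl ketone; this sets C4.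
4. Side-chain ketone: C8 by copper-catalysed asymmetric methyl conjugate addition to a dienone; C10 and the E-alkene by Johnson–Claisen chirality transfer from (3R,4E)-hept-4-en-3-ol, made from (E)-pent-2-enal and Et2Zn.

Assumption: the usual sense of induction holds ((+)-MIB gives the 3R alcohol, (S,R)-Josiphos the 4S ketone, the (2R,5R)-imidazolidinone the 2S aldehyde; otherwise the mirror-image ligand is used), and ketene bis(trimethylsilyl) acetal is treated as a purchasable reagent (otherwise one operation from trimethylsilyl acetate).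

Atom numbers C1–C14 in the "Why" lines refer to the target chain (C1 = CO2H, ring carbons C3–C6).

## Route

Step 1
Reactants: 1 (E)-pent-2-enal
Product: 2 (3R,4E)-hept-4-en-3-ol
Conditions: Et2Zn (1.5 equiv), (+)-MIB [(2R)-3-exo-morpholinoisoborneol, 4 mol%], hexane/toluene, 0 °C; aqueous work-up
Reagents that add atoms: diethylzinc, CC[Zn]CC
Why: Amino-alcohol-catalysed enantioselective 1,2-addition of a dialkylzinc to an enal, in which the chiral zinc alkoxide complex delivers ethyl to the Re face of the aldehyde and sets the carbinol centre as R (about 95% ee expected).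

Step 2
Reactants: 2 (3R,4E)-hept-4-en-3-ol
Product: 4 ethyl (3R,4E)-3-ethylhept-4-enoate, via mixed ketene acetal 3 (not isolated)
Conditions: CH3C(OEt)3 (6 equiv), EtCO2H (5 mol%), 140 °C, ethanol distilled off
Reagents that add atoms: triethyl orthoacetate, CC(OCC)(OCC)OCC
Why: Johnson–Claisen [3,3] rearrangement through a chair with the carbinol ethyl group equatorial, which gives the E-alkene and transfers the C–O stereocentre suprafacially to the new C–C stereocentre (C10, R).

Step 3
Reactants: 4 ethyl (3R,4E)-3-ethylhept-4-enoate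
Product: 6 (3E,6R,7E)-6-ethyldeca-3,7-dien-2-one, via aldehyde 5 (not isolated)
Conditions: i-Bu2AlH (1.05 equiv), CH2Cl2, −78 °C; then Ph3P=CHC(O)CH3 (1.5 equiv), −78 °C to 40 °C; Rochelle salt work-up
Reagents that add atoms: 1-(triphenylphosphoranylidene)propan-2-one, CC(=O)C=P(c1ccccc1)(c1ccccc1)c1ccccc1
Why: Half-reduction of the ester to the aluminium hemiacetal, which releases the volatile aldehyde on warming for an in-situ E-selective Wittig reaction with the stabilised keto ylide; the stereocentre is β to the carbonyl and cannot epimerise.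

Step 4
Reactants: 6 (3E,6R,7E)-6-ethyldeca-3,7-dien-2-one
Product: 7 (4S,6R,7E)-6-ethyl-4-methyldec-7-en-2-one
Conditions: MeMgBr (1.2 equiv), CuBr·SMe2 (5 mol%), (S)-1-[(R)-2-(diphenylphosphino)ferrocenyl]ethyldicyclohexylphosphine [(S,R)-Josiphos, 6 mol%], t-BuOMe, −75 °C; H2O quench
Reagents that add atoms: methylmagnesium bromide, C[Mg]Br
Why: Copper-catalysed asymmetric conjugate addition of a Grignard reagent to an acyclic E-enone, in which the chiral monovalent copper–diphosphine complex controls the face of methyl delivery and sets C8 as S; the remote C10 centre has little influence and the isolated alkene is inert.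

Step 5
Reactants: 7 (4S,6R,7E)-6-ethyl-4-methyldec-7-en-2-one
Product: 8 tert-butyl{[(4S,6R,7E)-6-ethyl-4-methyldeca-1,7-dien-2-yl]oxy}dimethylsilane
Conditions: LiN(i-Pr)2 (1.1 equiv, commercial solution), THF, −78 °C; t-BuMe2SiOTf (1.2 equiv), −78 °C; pentane/pH 7 work-up, used directly
Reagents that add atoms: tert-butyldimethylsilyl trifluoromethanesulfonate, CC(C)(C)[Si](C)(C)OS(=O)(=O)C(F)(F)F
Why: Kinetic deprotonation of the methyl ketone at the unhindered methyl group and O-silylation of the lithium enolate give the terminal silyl enol ether (above 95:5 expected); no stereocentre is touched.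

Step 6
Reactants: 8 tert-butyl{[(4S,6R,7E)-6-ethyl-4-methyldeca-1,7-dien-2-yl]oxy}dimethylsilane; 9 butanal
Product: 10 (2S,6S,8R,9E)-2,8-diethyl-6-methyl-4-oxododec-9-enal
Conditions: 9 (1.0 equiv), 8 (1.5 equiv; the excess returns as 7 on work-up), (2R,5R)-5-benzyl-2-tert-butyl-3-methylimidazolidin-4-one trifluoroacetate (20 mol%), (NH4)2Ce(NO3)6 (2.2 equiv), 2,6-di-tert-butylpyridine (2 equiv), H2O (2 equiv), DME, −20 °C, 24 h; crude product carried on
Reagents that add atoms: none
Why: Organo-SOMO α-enolation of an aldehyde: tetravalent cerium oxidises the chiral enamine of butanal to a three-π-electron radical cation (an enolonium equivalent), and the CH2 terminus of enol silane 8 attacks its α-carbon on the face anti to the benzyl group, joining two normally nucleophilic carbons (C4–C5) and setting C4 as S (about 90% ee expected).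

Step 7
Reactants: 10 (2S,6S,8R,9E)-2,8-diethyl-6-methyl-4-oxododec-9-enal
Product: 11 (2S,6S,8R,9E)-2,8-diethyl-1,1-dimethoxy-6-methyldodec-9-en-4-one
Conditions: MeOSiMe3 (2.5 equiv), Me3SiOTf (3 mol%), CH2Cl2, −78 °C; pyridine quench
Reagents that add atoms: methoxytrimethylsilane, CO[Si](C)(C)C
Why: Noyori acetalisation, which at −78 °C converts the aldehyde far faster than the ketone and does not enolise the α-stereocentre; the acetal later serves as the C3 electrophile for ring closure.

Step 8
Reactants: 11 (2S,6S,8R,9E)-2,8-diethyl-1,1-dimethoxy-6-methyldodec-9-en-4-one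
Product: 12 (3E,5R,7S,11S)-5,11-diethyl-9-ethylidene-12,12-dimethoxy-7-methyldodec-3-ene (ethylidene E/Z mixture)
Conditions: EtPPh3Br (2.5 equiv), KOt-Bu (2.4 equiv), THF, 0 °C to rt
Reagents that add atoms: ethyltriphenylphosphonium bromide, CC[P+](c1ccccc1)(c1ccccc1)c1ccccc1.[Br-]
Why: Wittig ethylidenation of the dialkyl ketone installs the C6 ethyl carbons; the acetal is inert, both stereocentres are β to the ketone, and the new alkene geometry is irrelevant because step 9 destroys it.

Step 9
Reactants: 12 (3E,5R,7S,11S)-5,11-diethyl-9-ethylidene-12,12-dimethoxy-7-methyldodec-3-ene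
Product: 15 (4S)-4,6-diethyl-6-[(2S,4R,5E)-4-ethyl-2-methyloct-5-en-1-yl]-3-methoxy-1,2-dioxane (mixture of C3/C6 epimers), via triethylsilyl peroxide 13 (not isolated), via hydroperoxide 14 (not isolated)
Conditions: Co(thd)2 [bis(2,2,6,6-tetramethylheptane-3,5-dionato)cobalt, 10 mol%], O2 (1 atm), Et3SiH (2 equiv), ClCH2CH2Cl, rt; silica plug; then p-TsOH·H2O (10 mol%), MeOH/CH2Cl2, 0 °C
Reagents that add atoms: dioxygen, O=O; triethylsilane, CC[SiH](CC)CC (silyl group present only in 13)
Why: Mukaiyama–Isayama hydroperoxysilylation, in which a cobalt hydride transfers hydrogen to the trisubstituted alkene (much faster than to the 1,2-disubstituted side-chain alkene) and the tertiary C6 radical traps O2, followed by acid desilylation and six-membered peroxy-acetalisation onto the dimethyl acetal; C6 forms without control (about 1:1) and is sorted after step 10.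

Step 10
Reactants: 15 (4S)-4,6-diethyl-6-[(2S,4R,5E)-4-ethyl-2-methyloct-5-en-1-yl]-3-methoxy-1,2-dioxane
Product: 17 2-[(3S,4S,6R)-4,6-diethyl-6-[(2S,4R,5E)-4-ethyl-2-methyloct-5-en-1-yl]-1,2-dioxan-3-yl]acetic acid, via trimethylsilyl ester 16 (not isolated)
Conditions: CH2=C(OSiMe3)2 (2 equiv), Me3SiOTf (0.2 equiv), CH2Cl2, −78 °C; pH 4 aqueous work-up; preparative HPLC to remove the 6-epimer and minor isomers
Reagents that add atoms: ketene bis(trimethylsilyl) acetal, C=C(O[Si](C)(C)C)O[Si](C)(C)C
Why: Mukaiyama-type addition of a silyl ketene acetal to a peroxycarbenium ion whose half-chair is locked with the C4 ethyl pseudo-equatorial (the alternative puts it syn-diaxial to a C6 alkyl group), so axial attack places the acetate arm cis to the C4 ethyl (C3 = S), and the silyl ester hydrolyses on work-up to give the acid without any base.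

## Compound list

1 | (E)-pent-2-enal | CC/C=C/C=O | starting material
2 | (3R,4E)-hept-4-en-3-ol | CC[C@@H](O)/C=C/CC | intermediate
3 | (3R,4E)-3-[(1-ethoxyethenyl)oxy]hept-4-ene (mixed ketene acetal) | CC[C@@H](OC(=C)OCC)/C=C/CC | intermediate (not isolated)
4 | ethyl (3R,4E)-3-ethylhept-4-enoate | CC/C=C/[C@H](CC)CC(=O)OCC | intermediate
5 | (3R,4E)-3-ethylhept-4-enal | CC/C=C/[C@H](CC)CC=O | intermediate (not isolated)
6 | (3E,6R,7E)-6-ethyldeca-3,7-dien-2-one | CC/C=C/[C@H](CC)C/C=C/C(C)=O | intermediate
7 | (4S,6R,7E)-6-ethyl-4-methyldec-7-en-2-one | CC/C=C/[C@H](CC)C[C@H](C)CC(C)=O | intermediate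
8 | tert-butyl{[(4S,6R,7E)-6-ethyl-4-methyldeca-1,7-dien-2-yl]oxy}dimethylsilane | CC/C=C/[C@H](CC)C[C@H](C)CC(=C)O[Si](C)(C)C(C)(C)C | intermediate
9 | butanal | CCCC=O | starting material
10 | (2S,6S,8R,9E)-2,8-diethyl-6-methyl-4-oxododec-9-enal | CC/C=C/[C@H](CC)C[C@H](C)CC(=O)C[C@H](CC)C=O | intermediate
11 | (2S,6S,8R,9E)-2,8-diethyl-1,1-dimethoxy-6-methyldodec-9-en-4-one | CC/C=C/[C@H](CC)C[C@H](C)CC(=O)C[C@H](CC)C(OC)OC | intermediate
12 | (3E,5R,7S,11S)-5,11-diethyl-9-ethylidene-12,12-dimethoxy-7-methyldodec-3-ene (ethylidene E/Z mixture) | CC/C=C/[C@H](CC)C[C@H](C)CC(=CC)C[C@H](CC)C(OC)OC | intermediate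
13 | triethyl{[(3E,5R,7S,11S)-5,9,11-triethyl-12,12-dimethoxy-7-methyldodec-3-en-9-yl]peroxy}silane (both C9 epimers) | CC/C=C/[C@H](CC)C[C@H](C)CC(CC)(OO[Si](CC)(CC)CC)C[C@H](CC)C(OC)OC | intermediate (not isolated)
14 | (3E,5R,7S,11S)-5,9,11-triethyl-9-hydroperoxy-12,12-dimethoxy-7-methyldodec-3-ene (both C9 epimers) | CC/C=C/[C@H](CC)C[C@H](C)CC(CC)(OO)C[C@H](CC)C(OC)OC | intermediate (not isolated)
15 | (4S)-4,6-diethyl-6-[(2S,4R,5E)-4-ethyl-2-methyloct-5-en-1-yl]-3-methoxy-1,2-dioxane (C3/C6 epimer mixture) | CC/C=C/[C@H](CC)C[C@H](C)CC1(CC)C[C@H](CC)C(OC)OO1 | intermediate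
16 | trimethylsilyl 2-[(3S,4S,6R)-4,6-diethyl-6-[(2S,4R,5E)-4-ethyl-2-methyloct-5-en-1-yl]-1,2-dioxan-3-yl]acetate (formed together with its 6-epimer) | CC/C=C/[C@H](CC)C[C@H](C)C[C@]1(CC)C[C@H](CC)[C@H](CC(=O)O[Si](C)(C)C)OO1 | intermediate (not isolated)
17 | 2-[(3S,4S,6R)-4,6-diethyl-6-[(2S,4R,5E)-4-ethyl-2-methyloct-5-en-1-yl]-1,2-dioxan-3-yl]acetic acid | CC/C=C/[C@H](CC)C[C@H](C)C[C@]1(CC)C[C@H](CC)[C@H](CC(=O)O)OO1 | target

## Step count and risk

Total step count: 10. Longest linear sequence: 10 steps (1 to 17); butanal 9 and all reagents are purchased.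

Stereocentres: C10 in steps 1–2, C8 in step 4, C4 in step 6, C3 in step 10. C6 is formed unselectively in step 9, so at most half of the material from step 9 becomes 17. The 6-epimer, together with the minor C4 and C8 diastereomers arising from the roughly 90–95% selectivity of steps 1, 4 and 6, is removed by the HPLC in step 10.

The three steps most likely to fail:

Step 6. The SOMO coupling has not been run with an enol silane of this size. Direct oxidation of 8 by the cerium salt, a moderate yield, or an ee below 90% are the likely problems. The fallback sets out from 8. N-Bromosuccinimide in THF at −78 °C converts it into the bromomethyl ketone (4S,6R,7E)-1-bromo-6-ethyl-4-methyldec-7-en-2-one F1. Butanal 9 is then alkylated with F1 under combined photoredox and enamine catalysis (Ru(bpy)3Cl2, a chiral imidazolidinone of the hand that gives the 2S aldehyde, 2,6-lutidine, DMF, visible light). Here the electrophilic α-keto radical from F1 adds to the chiral enamine, so the reversed polarity now sits on the ketone α-carbon. This gives 10, and the route continues at step 7.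

Step 9. The radical hydroperoxidation gives no control at C6, could touch the side-chain alkene, and the hydroperoxide must survive residual cobalt and acid. The fallback sets out from 12. Anhydrous ethereal H2O2 with catalytic camphorsulfonic acid exchanges one methoxy group for OOH and gives the hydroperoxy acetal (3E,5R,7S,11S)-5,11-diethyl-9-ethylidene-12-hydroperoxy-12-methoxy-7-methyldodec-3-ene F2. N-Iodosuccinimide in CH2Cl2 at 0 °C then closes the ring by 6-exo iodo-cycloperoxidation at the more substituted alkene carbon, a two-electron process through a chair that may bias C6. The product is (4S)-4-ethyl-6-[(2S,4R,5E)-4-ethyl-2-methyloct-5-en-1-yl]-6-(1-iodoethyl)-3-methoxy-1,2-dioxane F3. Bu3SnH with Et3B/air at −20 °C removes the iodine and returns 15, from which step 10 follows.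

Step 10. Bis-silyl ketene acetals have not been used with peroxycarbenium ions, the cis selectivity at C3 is predicted rather than measured, and the acid and its 6-epimer may be hard to separate. The fallback sets out from 15. TiCl4-mediated addition of commercial 1-(tert-butyldimethylsilyloxy)-1-methoxyethene in CH2Cl2 at −78 °C gives the neutral methyl 2-[(3S,4S,6R)-4,6-diethyl-6-[(2S,4R,5E)-4-ethyl-2-methyloct-5-en-1-yl]-1,2-dioxan-3-yl]acetate F4. Its 6-epimer is removed on silica, and LiOH in THF/H2O at 0 °C then gives 17.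

Further compounds
F1 | step 6 | (4S,6R,7E)-1-bromo-6-ethyl-4-methyldec-7-en-2-one | CC/C=C/[C@H](CC)C[C@H](C)CC(=O)CBr
F2 | step 9 | (3E,5R,7S,11S)-5,11-diethyl-9-ethylidene-12-hydroperoxy-12-methoxy-7-methyldodec-3-ene | CC/C=C/[C@H](CC)C[C@H](C)CC(=CC)C[C@H](CC)C(OC)OO
F3 | step 9 | (4S)-4-ethyl-6-[(2S,4R,5E)-4-ethyl-2-methyloct-5-en-1-yl]-6-(1-iodoethyl)-3-methoxy-1,2-dioxane | CC/C=C/[C@H](CC)C[C@H](C)CC1(C(C)I)C[C@H](CC)C(OC)OO1
F4 | step 10 | methyl 2-[(3S,4S,6R)-4,6-diethyl-6-[(2S,4R,5E)-4-ethyl-2-methyloct-5-en-1-yl]-1,2-dioxan-3-yl]acetate | CC/C=C/[C@H](CC)C[C@H](C)C[C@]1(CC)C[C@H](CC)[C@H](CC(=O)OC)OO1
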